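- You ask for a quick number and suspect that west leads, so I take the easy step first and see what the runs can carry.

| setting | dawn | midnight | autumn | west | north | south | south-east |
|---|---|---|---|---|---|---|---|
| substrate | 10 mM | 10 mM | 26 mM | 40 mM | 10 mM | 40 mM | 10 mM |
| coupling partner | 0.90 equiv | 0.90 equiv | 0.90 equiv | 0.900 equiv | 0.900 equiv | 0.900 equiv | 0.900 equiv |
| precatalyst | 0.32 mol% | 1.8 mol% | 2.1 mol% | 2.1 mol% | 0.5 mol% | 0.5 mol% | 2.1 mol% |
| temperature | 10 °C | 25 °C | 10 °C | 25 °C | 25 °C | 25 °C | 25 °C |
| remark | run made earlier | run made earlier | run made earlier |  |  |  |  |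
| time |  |  |  | 30 h | 30 h | 30 h | 30 h |

| run | time / h | intermediate / % | product / % | substrate / % |
|---|---|---|---|---|
| dawn | 3.00 | 0.5 | 0 | 100.7 |
| dawn | 6.00 | 0 | 0.6 | 99.6 |
| dawn | 12.0 | 0.4 | 0 | 99.8 |
| dawn | 25.0 | 0.6 | 0.8 | 98.7 |
| dawn | 40.0 | 1.5 | 0 | 98.1 |
| midnight | 2.00 | 0.5 | 0.1 | 99.3 |
| midnight | 5.00 | 3.8 | 0 | 97.2 |
| midnight | 10.0 | 11.4 | 0.3 | 88.0 |
| midnight | 15.0 | 22.2 | 1.0 | 76.4 |
| midnight | 20.0 | 36.5 | 1.6 | 62.1 |
| autumn | 3.00 | 0 | 0.6 | 99.0 |
| autumn | 6.00 | 0.3 | 0 | 100.0 |
| autumn | 12.0 | 2.7 | 0 | 98.4 |
| autumn | 25.0 | 8.3 | 0 | 90.6 |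
| autumn | 40.0 | 21.2 | 1.7 | 78.6 |

(scatter of a reading: 0.5 percentage points)

- a reading or a percentage of product counts all its forms, free or not

- ranking by amount of intermediate, in percent of the substrate charged, from high to low, at 30 h (west / north / south / south-east)
- the same order at 5.0 d (west / north / south / south-east)
- the amount of intermediate, in percent of the substrate charged of the flask you put first, at 30 h
- the amount of intermediate, in percent of the substrate charged of the flask you put last, at 30 h

- Midnight is the one run at 25 °C, and its substrate falls slowly, then faster, as if catalyst were building up steadily from the precatalyst.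
- I therefore treat the loss as pseudo-first-order in substrate with a rate constant growing in time: -ln f = (c/m)·(t/τ)·(t/τ), where f is the share of substrate left, c the precatalyst charged in mM, m that charge in midnight, t the time and τ a ramp time.
- The ramp time τ, the time at which -ln f reaches unity at midnight's charge and the nearly constant quantity that I freeze, reads 28.9 h at 15.0 h and 29.0 h at 20.0 h.
- Millimolar charge, and not mol%, looks like the right measure: at 40.0 h and 10 °C, autumn holds 17.1 times dawn's precatalyst and shows 12.6 times its exponent, a rough figure since dawn's loss is near the scatter.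
- At 30 h, τ gives substrate consumed: 99.3 % in west, 71.4 % in south-east, 69.6 % in south and 25.8 % in north.
- Your hunch has this for it: west has consumed nearly all its substrate. But west holds 4.00 times the partner and 16.8 times the precatalyst of north, so if the onward step needs both, I expect west to send more of its intermediate onward than north.
- Midnight's product share at 20.0 h, 4.20 %, gives me about 68.4 % for south-east, which I put first, and 24.7 % for north, which I put last at 30 h and first at 5.0 d. West against south I leave open.
- The forecast ranks south-east > south > west > north at 30 h and north > south > south-east > west at 5.0 d, with 61 % (52 % to 70 %) and 25 % (18 % to 32 %), and says “West is past its maximum”; it commits to south above west, where I leave the pair open.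
- The flasks give south-east > west > south > north at 30 h and north > south-east > south > west at 5.0 d, with south-east at 64.7 % and north at 24.3 %.

    substrate + catalyst → catalyst + intermediate (k = 0.340 /M/s, Ea = 47.0 kJ/mol)
    precatalyst → catalyst (k = 3.20 × 10⁻⁶ /s, Ea = 104 kJ/mol)
    coupling partner + catalyst + intermediate → catalyst + product (k = 4.10 /M²/s, Ea = 38.0 kJ/mol)
    coupling partner + product ⇌ idle adduct, settled at all times (K = 890 /M, ΔH = −6.00 kJ/mol)
    (constants at 25 °C)

- South-east keeps 30.4 % of its substrate at 30.0 h, and τ gave 28.6 %. A neighbouring flask is south-east with 2.5 mM of substrate, a quarter of the charge at the same mol%, so c is 0.0525 mM and τ gives 73.2 % left. That neighbouring flask keeps 74.2 % of its substrate, and its intermediate stands at 25.6 %.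

(All runs were generated by integration with made-up constants; the scatter is artificial.)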